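**Retrosynthetic overview**

- Feature: with chains numbered from the dienoate carbonyl C1 (primes for the lactone half), the oxygen of each head sits on C12/C12', a plain chain methylene β to the C14/C14' carboxyl carbon. In the lactone half this oxygen closes the oxetan-2-one O–C12'–C13'–C14', so each head is the β-C–H lactonisation product of an unoxidised acid.
- The C12–O ester is cut (Yamaguchi) into acid 20 (O-silyl lactone half) and hydroxy diester 26, which comes from acyl–oxygen hydrolysis of the (12S,13S) lactone 24.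
- In each half C5–C6 is made by nickel reductive coupling of bromodienoate 14 with a bromo lactone, and the C13 CH2OH by trans hydroxymethylation of the lactone enolate with formaldehyde.
- The oxetan-2-one is the only ring and is closed first: step 5 gives the (12'R) ring that stays in the target, step 6 (mirror ligand) the (12S) ring that is opened again in step 17.
- Acid 7 is reached in four steps from (S)-3-bromo-2-methylpropan-1-ol, which supplies C7/C7'.

Key step: step 5

Assumption: the sense of induction of the chiral ligand in the C–H lactonisation cannot be predicted and is to be established on the first run; one enantiomer is taken to give the (4R)-lactone and its mirror image the (4S)-lactone.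

**Route**

Step 1
Reactants: 1 (2S)-3-bromo-2-methylpropan-1-ol
Product: 2 [(2S)-3-bromo-2-methylpropoxy](tert-butyl)dimethylsilane
Conditions: TBSCl, imidazole, CH2Cl2, 0 → 20 °C
Reagents that add atoms: tert-butyldimethylsilyl chloride, CC(C)(C)[Si](C)(C)Cl
Why: Imidazole-promoted silylation of the primary alcohol masks the hydroxyl for the Grignard coupling and does not touch the stereocentre.

Step 2
Reactants: 2 [(2S)-3-bromo-2-methylpropoxy](tert-butyl)dimethylsilane; 3 7-bromohept-1-ene
Product: 5 tert-butyldimethyl{[(2R)-2-methyldec-9-en-1-yl]oxy}silane, via hept-6-en-1-ylmagnesium bromide 4 (not isolated)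
Conditions: 3, Mg, THF, 40 °C; then 2, Li2CuCl4 (3 mol%), NMP, THF, 0 → 20 °C
Reagents that add atoms: none
Why: Copper-catalysed alkyl–alkyl cross-coupling of a primary bromide with a primary Grignard reagent should form C8–C9 without involving the neighbouring stereocentre, whose descriptor changes from S to R only through the change in substituent priority.

Step 3
Reactants: 5 tert-butyldimethyl{[(2R)-2-methyldec-9-en-1-yl]oxy}silane
Product: 6 (9R)-10-bromo-9-methyldec-1-ene
Conditions: Ph3PBr2, CH2Cl2, 0 → 20 °C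
Reagents that add atoms: triphenylphosphine dibromide, BrP(Br)(c1ccccc1)(c1ccccc1)c1ccccc1
Why: Triphenylphosphine dibromide converts primary silyl ethers directly into bromides (silyl transfer to bromide, then SN2 of bromide on the alkoxyphosphonium ion), so deprotection and bromination are one operation at a carbon that is not stereogenic.

Step 4
Reactants: 6 (9R)-10-bromo-9-methyldec-1-ene
Product: 7 (8R)-9-bromo-8-methylnonanoic acid
Conditions: RuCl3·xH2O (2 mol%), NaIO4, EtOAc/MeCN/H2O, 20 °C
Reagents that add atoms: sodium periodate, [Na+].[O-]I(=O)(=O)=O; water, O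
Why: Oxidative cleavage of the terminal alkene by catalytic RuO4 should give the acid with loss of the terminal carbon and leave the primary bromide intact.

Step 5
Reactants: 7 (8R)-9-bromo-8-methylnonanoic acid
Product: 8 (4R)-4-[(5R)-6-bromo-5-methylhexyl]oxetan-2-one
Conditions: Pd(OAc)2 (10 mol%), 3-acetamido-4,4-dimethylpentanoic acid (20 mol%; the enantiomer that delivers the (4R)-lactone), CsHCO3 (0.5 equiv), TBHP (70% in water, 2 equiv), 1,1,1,3,3,3-hexafluoropropan-2-ol (HFIP), 60 °C
Reagents that add atoms: none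
Why: Proposed new method: the carboxylate of 7 binds divalent palladium, the N-acetyl amino acid ligand acts as internal base in a concerted metalation–deprotonation that removes one of the two diastereotopic C12' hydrogens, and the five-membered palladacycle (Pd, O, C14', C13', C12') is oxidised by TBHP to tetravalent palladium, from which C12'–O reductive elimination gives the lactone and returns divalent palladium. The closest known reactions are the palladium-catalysed β-C–H lactonisation of free aliphatic acids at methyl groups with TBHP in HFIP and the ligand-controlled enantioselective β-methylene C–H activation with chiral mono-protected amino acid-type ligands; an enantioselective lactonisation at the methylene of an unbranched acid has not been shown. The oxetan-2-one (O–C12'–C13'–C14') closes by C–O bond formation at the palladated carbon, formally a 4-exo-tet closure. The new stereocentre C12' is set by the chiral ligand, which differentiates the two diastereomeric metalation transition states; C7' is five bonds away and should not interfere, so the step is under catalyst control. The step needs β over γ selectivity, which the five-membered palladacycle of the bidentate ligand should secure, and oxidation faster than β-hydride elimination toward C13' or C11', which the strong peroxide oxidant in HFIP and the rigid chelate should favour. The primary bromide and the tertiary C7'–H carry no directing group and should remain untouched.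

Step 6
Reactants: 7 (8R)-9-bromo-8-methylnonanoic acid
Product: 9 (4S)-4-[(5R)-6-bromo-5-methylhexyl]oxetan-2-one
Conditions: Pd(OAc)2 (10 mol%), 3-acetamido-4,4-dimethylpentanoic acid (20 mol%; the enantiomer that delivers the (4S)-lactone), CsHCO3 (0.5 equiv), TBHP (70% in water, 2 equiv), HFIP, 60 °C
Reagents that add atoms: none
Why: Proposed new method: the same carboxylate-directed palladation, oxidation to tetravalent palladium and C–O reductive elimination as in step 5 (closest known type: palladium-catalysed β-methyl C–H lactonisation of free acids with TBHP) is run with the mirror-image ligand, which should remove the other diastereotopic C12 hydrogen and give the (4S)-lactone under catalyst control.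

Step 7
Reactants: 10 propyne
Product: 11 (E)-2-bromo-1-iodoprop-1-ene
Conditions: IBr, CH2Cl2, −78 → 0 °C
Reagents that add atoms: iodine monobromide, BrI
Why: Electrophilic anti addition of I–Br across the terminal alkyne should place iodine on the terminal carbon and bromide on the internal carbon (Markovnikov opening of the iodonium ion), giving the E-dihalide with two halogens of different reactivity.

Step 8
Reactants: 12 tert-butyl but-2-ynoate
Product: 13 tert-butyl (2Z)-3-(4,4,5,5-tetramethyl-1,3,2-dioxaborolan-2-yl)but-2-enoate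
Conditions: B2pin2, CuCl (3 mol%), NaOtBu (6 mol%), Xantphos (3 mol%), MeOH (2 equiv), THF, 20 °C
Reagents that add atoms: bis(pinacolato)diboron, CC1(C)OB(OC1(C)C)B1OC(C)(C)C(C)(C)O1
Why: Copper-catalysed conjugate borylation with protonation is a syn hydroboration of the ynoate, so boron on C3 and hydrogen on C2 end up on the same side and the boryl group is trans to the ester.

Step 9
Reactants: 13 tert-butyl (2Z)-3-(4,4,5,5-tetramethyl-1,3,2-dioxaborolan-2-yl)but-2-enoate; 11 (E)-2-bromo-1-iodoprop-1-ene
Product: 14 tert-butyl (2E,4E)-5-bromo-3-methylhexa-2,4-dienoate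
Conditions: Pd(PPh3)4 (5 mol%), K3PO4 (aq.), THF, 20 °C
Reagents that add atoms: none
Why: Suzuki–Miyaura coupling should take place at the C–I bond only (oxidative addition to zerovalent palladium is much faster than at C–Br) with retention at both alkenes, which fixes the 2E,4E geometry and keeps the vinyl bromide.

Step 10
Reactants: 8 (4R)-4-[(5R)-6-bromo-5-methylhexyl]oxetan-2-one; 15 formaldehyde
Product: 17 (3R,4R)-4-[(5R)-6-bromo-5-methylhexyl]-3-(hydroxymethyl)oxetan-2-one, via lithium enolate 16 (not isolated)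
Conditions: LiN(iPr)2, THF, −78 °C; then monomeric 15 (gas from cracked paraformaldehyde), −78 °C; AcOH, −78 °C
Reagents that add atoms: none
Why: Aldol hydroxymethylation of the β-lactone lithium enolate, which does not undergo β-elimination at −78 °C, should add formaldehyde on the face anti to the C12' substituent and so set C13' trans (3R,4R), while the β-branched primary bromide is too slow an electrophile at this temperature.

Step 11
Reactants: 17 (3R,4R)-4-[(5R)-6-bromo-5-methylhexyl]-3-(hydroxymethyl)oxetan-2-one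
Product: 18 (3R,4R)-4-[(5R)-6-bromo-5-methylhexyl]-3-{[(tert-butyldiphenylsilyl)oxy]methyl}oxetan-2-one
Conditions: TBDPSCl, imidazole, CH2Cl2, 0 → 20 °C
Reagents that add atoms: tert-butyldiphenylsilyl chloride, CC(C)(C)[Si](Cl)(c1ccccc1)c1ccccc1
Why: Silylation of the primary alcohol gives an ether that withstands the later acidolysis of the tert-butyl ester, and the mild conditions should not open the lactone.

Step 12
Reactants: 18 (3R,4R)-4-[(5R)-6-bromo-5-methylhexyl]-3-{[(tert-butyldiphenylsilyl)oxy]methyl}oxetan-2-one; 14 tert-butyl (2E,4E)-5-bromo-3-methylhexa-2,4-dienoate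
Product: 19 tert-butyl (2E,4E,7R)-11-[(2R,3R)-3-{[(tert-butyldiphenylsilyl)oxy]methyl}-4-oxooxetan-2-yl]-3,5,7-trimethylundeca-2,4-dienoate
Conditions: NiBr2·dme (10 mol%; dme = 1,2-dimethoxyethane), 4,4'-di-tert-butyl-2,2'-bipyridine (10 mol%), Mn powder (2 equiv), DMA, 20 °C
Reagents that add atoms: none
Why: Nickel-catalysed reductive cross-electrophile coupling (zerovalent nickel adds to the sp2 C–Br bond, the alkyl radical from the sp3 bromide is captured, Mn is the terminal reductant) should form C5'–C6' with retention of the alkene geometry and tolerates esters and silyl ethers.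

Step 13
Reactants: 19 tert-butyl (2E,4E,7R)-11-[(2R,3R)-3-{[(tert-butyldiphenylsilyl)oxy]methyl}-4-oxooxetan-2-yl]-3,5,7-trimethylundeca-2,4-dienoate
Product: 20 (2E,4E,7R)-11-[(2R,3R)-3-{[(tert-butyldiphenylsilyl)oxy]methyl}-4-oxooxetan-2-yl]-3,5,7-trimethylundeca-2,4-dienoic acid
Conditions: TFA/CH2Cl2 (1:4), 0 °C
Reagents that add atoms: none
Why: Acidolysis of the tert-butyl ester through the tert-butyl cation should free the dienoic acid, while the primary TBDPS ether and the β-lactone are stable to anhydrous TFA at 0 °C.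

Step 14
Reactants: 9 (4S)-4-[(5R)-6-bromo-5-methylhexyl]oxetan-2-one; 15 formaldehyde
Product: 22 (3S,4S)-4-[(5R)-6-bromo-5-methylhexyl]-3-(hydroxymethyl)oxetan-2-one, via lithium enolate 21 (not isolated)
Conditions: LiN(iPr)2, THF, −78 °C; then monomeric 15 (gas from cracked paraformaldehyde), −78 °C; AcOH, −78 °C
Reagents that add atoms: none
Why: The same aldol hydroxymethylation of the β-lactone enolate as in step 10 should add formaldehyde anti to the C12 substituent and set C13 trans, here (3S,4S).

Step 15
Reactants: 22 (3S,4S)-4-[(5R)-6-bromo-5-methylhexyl]-3-(hydroxymethyl)oxetan-2-one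
Product: 23 (3S,4S)-4-[(5R)-6-bromo-5-methylhexyl]-3-{[(tert-butyldiphenylsilyl)oxy]methyl}oxetan-2-one
Conditions: TBDPSCl, imidazole, CH2Cl2, 0 → 20 °C
Reagents that add atoms: tert-butyldiphenylsilyl chloride, CC(C)(C)[Si](Cl)(c1ccccc1)c1ccccc1
Why: Silylation of the primary alcohol gives an ether that survives the hydroxide opening of the lactone, the esterification and the acidolysis that follow.

Step 16
Reactants: 23 (3S,4S)-4-[(5R)-6-bromo-5-methylhexyl]-3-{[(tert-butyldiphenylsilyl)oxy]methyl}oxetan-2-one; 14 tert-butyl (2E,4E)-5-bromo-3-methylhexa-2,4-dienoate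
Product: 24 tert-butyl (2E,4E,7R)-11-[(2S,3S)-3-{[(tert-butyldiphenylsilyl)oxy]methyl}-4-oxooxetan-2-yl]-3,5,7-trimethylundeca-2,4-dienoate
Conditions: NiBr2·dme (10 mol%), 4,4'-di-tert-butyl-2,2'-bipyridine (10 mol%), Mn powder (2 equiv), DMA, 20 °C
Reagents that add atoms: none
Why: The same nickel-catalysed reductive cross-electrophile coupling as in step 12 should join the vinyl and alkyl bromides at C5–C6 with retention of the alkene geometry.

Step 17
Reactants: 24 tert-butyl (2E,4E,7R)-11-[(2S,3S)-3-{[(tert-butyldiphenylsilyl)oxy]methyl}-4-oxooxetan-2-yl]-3,5,7-trimethylundeca-2,4-dienoate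
Product: 25 1-tert-butyl hydrogen (2E,4E,7R,12S,13S)-13-{[(tert-butyldiphenylsilyl)oxy]methyl}-12-hydroxy-3,5,7-trimethyltetradeca-2,4-dienedioate
Conditions: LiOH, THF/H2O, 0 °C; then HCl (aq.) to pH 3
Reagents that add atoms: lithium hydroxide, [Li+].[OH-]
Why: Hydroxide attacks the strained lactone at the acyl carbon (acyl–oxygen cleavage), so C12 and C13 keep their configuration, and the tert-butyl ester and the silyl ether resist LiOH at 0 °C.

Step 18
Reactants: 25 1-tert-butyl hydrogen (2E,4E,7R,12S,13S)-13-{[(tert-butyldiphenylsilyl)oxy]methyl}-12-hydroxy-3,5,7-trimethyltetradeca-2,4-dienedioate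
Product: 26 di-tert-butyl (2E,4E,7R,12S,13S)-13-{[(tert-butyldiphenylsilyl)oxy]methyl}-12-hydroxy-3,5,7-trimethyltetradeca-2,4-dienedioate
Conditions: tert-butyl 2,2,2-trichloroacetimidate, cyclohexane/CH2Cl2, 20 °C
Reagents that add atoms: tert-butyl 2,2,2-trichloroacetimidate, CC(C)(C)OC(=N)C(Cl)(Cl)Cl
Why: The imidate is protonated only by the carboxylic acid and then transfers a tert-butyl cation to the carboxylate, so the acid is esterified chemoselectively and the secondary alcohol stays free because no Lewis acid is added.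

Step 19
Reactants: 20 (2E,4E,7R)-11-[(2R,3R)-3-{[(tert-butyldiphenylsilyl)oxy]methyl}-4-oxooxetan-2-yl]-3,5,7-trimethylundeca-2,4-dienoic acid; 26 di-tert-butyl (2E,4E,7R,12S,13S)-13-{[(tert-butyldiphenylsilyl)oxy]methyl}-12-hydroxy-3,5,7-trimethyltetradeca-2,4-dienedioate
Product: 28 di-tert-butyl (2E,4E,7R,12S,13S)-13-{[(tert-butyldiphenylsilyl)oxy]methyl}-12-{[(2E,4E,7R)-11-[(2R,3R)-3-{[(tert-butyldiphenylsilyl)oxy]methyl}-4-oxooxetan-2-yl]-3,5,7-trimethylundeca-2,4-dienoyl]oxy}-3,5,7-trimethyltetradeca-2,4-dienedioate, via mixed anhydride 27 (not isolated)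
Conditions: 20, 2,4,6-trichlorobenzoyl chloride, Et3N, toluene, 20 °C; then 26, DMAP, 20 °C
Reagents that add atoms: none
Why: Yamaguchi esterification, in which DMAP attacks the mixed anhydride at the dienoyl carbonyl and the acylpyridinium ion acylates the hindered C12 hydroxyl, should form the ester with retention at C12.

Step 20
Reactants: 28 di-tert-butyl (2E,4E,7R,12S,13S)-13-{[(tert-butyldiphenylsilyl)oxy]methyl}-12-{[(2E,4E,7R)-11-[(2R,3R)-3-{[(tert-butyldiphenylsilyl)oxy]methyl}-4-oxooxetan-2-yl]-3,5,7-trimethylundeca-2,4-dienoyl]oxy}-3,5,7-trimethyltetradeca-2,4-dienedioate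
Product: 29 (2E,4E,7R,12S,13S)-13-{[(tert-butyldiphenylsilyl)oxy]methyl}-12-{[(2E,4E,7R)-11-[(2R,3R)-3-{[(tert-butyldiphenylsilyl)oxy]methyl}-4-oxooxetan-2-yl]-3,5,7-trimethylundeca-2,4-dienoyl]oxy}-3,5,7-trimethyltetradeca-2,4-dienedioic acid
Conditions: TFA/CH2Cl2 (1:3), 0 → 20 °C
Reagents that add atoms: none
Why: Acidolysis should remove both tert-butyl esters, while the TBDPS ethers, the β-lactone and the C12 dienoate ester are stable to anhydrous TFA and no free hydroxyl is present that could be trifluoroacetylated.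

Step 21
Reactants: 29 (2E,4E,7R,12S,13S)-13-{[(tert-butyldiphenylsilyl)oxy]methyl}-12-{[(2E,4E,7R)-11-[(2R,3R)-3-{[(tert-butyldiphenylsilyl)oxy]methyl}-4-oxooxetan-2-yl]-3,5,7-trimethylundeca-2,4-dienoyl]oxy}-3,5,7-trimethyltetradeca-2,4-dienedioic acid
Product: 30 target
Conditions: HF·pyridine, THF/pyridine, 0 → 20 °C
Reagents that add atoms: none
Why: Fluoride-mediated desilylation under buffered acidic conditions should cleave both primary TBDPS ethers without opening the β-lactone or moving the C12 acyl group.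

**Compound list**

1 | (2S)-3-bromo-2-methylpropan-1-ol | OC[C@H](C)CBr | starting material
2 | [(2S)-3-bromo-2-methylpropoxy](tert-butyl)dimethylsilane | CC(C)(C)[Si](C)(C)OC[C@H](C)CBr | intermediate
3 | 7-bromohept-1-ene | C=CCCCCCBr | starting material
4 | hept-6-en-1-ylmagnesium bromide | C=CCCCCC[Mg]Br | intermediate
5 | tert-butyldimethyl{[(2R)-2-methyldec-9-en-1-yl]oxy}silane | CC(C)(C)[Si](C)(C)OC[C@H](C)CCCCCCC=C | intermediate
6 | (9R)-10-bromo-9-methyldec-1-ene | BrC[C@H](C)CCCCCCC=C | intermediate
7 | (8R)-9-bromo-8-methylnonanoic acid | BrC[C@H](C)CCCCCCC(=O)O | intermediate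
8 | (4R)-4-[(5R)-6-bromo-5-methylhexyl]oxetan-2-one | BrC[C@H](C)CCCC[C@H]1OC(=O)C1 | intermediate
9 | (4S)-4-[(5R)-6-bromo-5-methylhexyl]oxetan-2-one | BrC[C@H](C)CCCC[C@@H]1OC(=O)C1 | intermediate
10 | propyne | CC#C | starting material
11 | (E)-2-bromo-1-iodoprop-1-ene | C/C(Br)=C\I | intermediate
12 | tert-butyl but-2-ynoate | CC#CC(=O)OC(C)(C)C | starting material
13 | tert-butyl (2Z)-3-(4,4,5,5-tetramethyl-1,3,2-dioxaborolan-2-yl)but-2-enoate | C/C(B1OC(C)(C)C(C)(C)O1)=C\C(=O)OC(C)(C)C | intermediate
14 | tert-butyl (2E,4E)-5-bromo-3-methylhexa-2,4-dienoate | CC(=C\C(=O)OC(C)(C)C)/C=C(\C)Br | intermediate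
15 | formaldehyde | C=O | starting material
16 | lithium enolate of 8 | BrC[C@H](C)CCCC[C@H]1OC(O[Li])=C1 | intermediate
17 | (3R,4R)-4-[(5R)-6-bromo-5-methylhexyl]-3-(hydroxymethyl)oxetan-2-one | BrC[C@H](C)CCCC[C@H]1OC(=O)[C@@H]1CO | intermediate
18 | (3R,4R)-4-[(5R)-6-bromo-5-methylhexyl]-3-{[(tert-butyldiphenylsilyl)oxy]methyl}oxetan-2-one | BrC[C@H](C)CCCC[C@H]1OC(=O)[C@@H]1CO[Si](c2ccccc2)(c2ccccc2)C(C)(C)C | intermediate
19 | tert-butyl (2E,4E,7R)-11-[(2R,3R)-3-{[(tert-butyldiphenylsilyl)oxy]methyl}-4-oxooxetan-2-yl]-3,5,7-trimethylundeca-2,4-dienoate | CC(=C\C(=O)OC(C)(C)C)/C=C(\C)C[C@H](C)CCCC[C@H]1OC(=O)[C@@H]1CO[Si](c2ccccc2)(c2ccccc2)C(C)(C)C | intermediate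
20 | (2E,4E,7R)-11-[(2R,3R)-3-{[(tert-butyldiphenylsilyl)oxy]methyl}-4-oxooxetan-2-yl]-3,5,7-trimethylundeca-2,4-dienoic acid | CC(=C\C(=O)O)/C=C(\C)C[C@H](C)CCCC[C@H]1OC(=O)[C@@H]1CO[Si](c2ccccc2)(c2ccccc2)C(C)(C)C | intermediate
21 | lithium enolate of 9 | BrC[C@H](C)CCCC[C@@H]1OC(O[Li])=C1 | intermediate
22 | (3S,4S)-4-[(5R)-6-bromo-5-methylhexyl]-3-(hydroxymethyl)oxetan-2-one | BrC[C@H](C)CCCC[C@@H]1OC(=O)[C@H]1CO | intermediate
23 | (3S,4S)-4-[(5R)-6-bromo-5-methylhexyl]-3-{[(tert-butyldiphenylsilyl)oxy]methyl}oxetan-2-one | BrC[C@H](C)CCCC[C@@H]1OC(=O)[C@H]1CO[Si](c2ccccc2)(c2ccccc2)C(C)(C)C | intermediate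
24 | tert-butyl (2E,4E,7R)-11-[(2S,3S)-3-{[(tert-butyldiphenylsilyl)oxy]methyl}-4-oxooxetan-2-yl]-3,5,7-trimethylundeca-2,4-dienoate | CC(=C\C(=O)OC(C)(C)C)/C=C(\C)C[C@H](C)CCCC[C@@H]1OC(=O)[C@H]1CO[Si](c2ccccc2)(c2ccccc2)C(C)(C)C | intermediate
25 | 1-tert-butyl hydrogen (2E,4E,7R,12S,13S)-13-{[(tert-butyldiphenylsilyl)oxy]methyl}-12-hydroxy-3,5,7-trimethyltetradeca-2,4-dienedioate | CC(=C\C(=O)OC(C)(C)C)/C=C(\C)C[C@H](C)CCCC[C@H](O)[C@H](CO[Si](c2ccccc2)(c2ccccc2)C(C)(C)C)C(=O)O | intermediate
26 | di-tert-butyl (2E,4E,7R,12S,13S)-13-{[(tert-butyldiphenylsilyl)oxy]methyl}-12-hydroxy-3,5,7-trimethyltetradeca-2,4-dienedioate | CC(=C\C(=O)OC(C)(C)C)/C=C(\C)C[C@H](C)CCCC[C@H](O)[C@H](CO[Si](c2ccccc2)(c2ccccc2)C(C)(C)C)C(=O)OC(C)(C)C | intermediate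
27 | mixed anhydride of 20 with 2,4,6-trichlorobenzoic acid | CC(=C\C(=O)OC(=O)c3c(Cl)cc(Cl)cc3Cl)/C=C(\C)C[C@H](C)CCCC[C@H]1OC(=O)[C@@H]1CO[Si](c2ccccc2)(c2ccccc2)C(C)(C)C | intermediate
28 | di-tert-butyl (2E,4E,7R,12S,13S)-13-{[(tert-butyldiphenylsilyl)oxy]methyl}-12-{[(2E,4E,7R)-11-[(2R,3R)-3-{[(tert-butyldiphenylsilyl)oxy]methyl}-4-oxooxetan-2-yl]-3,5,7-trimethylundeca-2,4-dienoyl]oxy}-3,5,7-trimethyltetradeca-2,4-dienedioate | CC(=C\C(=O)OC(C)(C)C)/C=C(\C)C[C@H](C)CCCC[C@H](OC(=O)/C=C(C)/C=C(\C)C[C@H](C)CCCC[C@H]1OC(=O)[C@@H]1CO[Si](c2ccccc2)(c2ccccc2)C(C)(C)C)[C@H](CO[Si](c3ccccc3)(c3ccccc3)C(C)(C)C)C(=O)OC(C)(C)C | intermediate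
29 | (2E,4E,7R,12S,13S)-13-{[(tert-butyldiphenylsilyl)oxy]methyl}-12-{[(2E,4E,7R)-11-[(2R,3R)-3-{[(tert-butyldiphenylsilyl)oxy]methyl}-4-oxooxetan-2-yl]-3,5,7-trimethylundeca-2,4-dienoyl]oxy}-3,5,7-trimethyltetradeca-2,4-dienedioic acid | CC(=C\C(=O)O)/C=C(\C)C[C@H](C)CCCC[C@H](OC(=O)/C=C(C)/C=C(\C)C[C@H](C)CCCC[C@H]1OC(=O)[C@@H]1CO[Si](c2ccccc2)(c2ccccc2)C(C)(C)C)[C@H](CO[Si](c3ccccc3)(c3ccccc3)C(C)(C)C)C(=O)O | intermediate
30 | target | CC(=C\C(=O)O)/C=C(\C)C[C@H](C)CCCC[C@H](OC(=O)/C=C(C)/C=C(\C)C[C@H](C)CCCC[C@H]1OC(=O)[C@@H]1CO)[C@H](CO)C(=O)O | target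

**Step count**

Total: 21 steps. Longest linear sequence: 13 steps (steps 1–4, 6, 14–18, 19–21).

**Steps most likely to fail**

1. Step 5 (new chemistry). The palladacycle may undergo β-hydride elimination before the peroxide oxidises it, so that dehydrogenation replaces lactonisation. Palladation may also occur at the γ-methylene, or the ligand may discriminate the two diastereotopic C12' hydrogens poorly. The fallback sets out from 2 and returns at 8, building the ring by a known catalytic asymmetric ketene–aldehyde cycloaddition. Bromide 2 would be coupled under the conditions of step 2 with pent-4-en-1-ylmagnesium bromide F1 (from 5-bromopent-1-ene and Mg) to give tert-butyldimethyl{[(2R)-2-methyloct-7-en-1-yl]oxy}silane F2. Ph3PBr2 would convert this into (7R)-8-bromo-7-methyloct-1-ene F3, and ozonolysis with PPh3 work-up would give (6R)-7-bromo-6-methylheptanal F4. Acetyl chloride and iPr2NEt would then generate ketene F5 in the flask, and the O-trimethylsilyl cinchona alkaloid (quinine or quinidine series, whichever leads to the 4R ring) with LiClO4 in CH2Cl2/Et2O at −78 °C should catalyse the [2+2] cycloaddition to 8. C12' is then set by the alkaloid catalyst.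

2. Step 6 (new chemistry). The same processes as in step 5 may intervene, and the mirror-image ligand may be the mismatched or less accessible one. The fallback sets out from 8 and returns at 9 by inverting C12. Lactone 8 would be saponified (LiOH, THF/H2O, 0 °C; acyl–oxygen cleavage, retention) to (3R,8R)-9-bromo-3-hydroxy-8-methylnonanoic acid F6. Mitsunobu lactonisation (PPh3, DIAD, THF, −78 → 0 °C) would then activate the hydroxyl group and let the carboxylate close the ring by SN2 with inversion, which should give 9.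

3. Step 12 (the same coupling is run again in step 16). Low-valent nickel or the manganese halide may open the β-lactone, homocoupling of either bromide may dominate, or the C4'=C5' geometry may be partly lost at the dienylnickel stage. The fallback sets out from 18 and returns at 19, replacing the radical cross-electrophile coupling by a two-stage polar coupling. Zinc insertion into 18 (Zn dust, LiCl, THF, 50 °C) would give the alkylzinc bromide {(2R)-6-[(2R,3R)-3-{[(tert-butyldiphenylsilyl)oxy]methyl}-4-oxooxetan-2-yl]-2-methylhexyl}zinc bromide F7. Negishi coupling of F7 with 14 (Pd(OAc)2, SPhos, THF, 20 °C) should then give 19 with retention of the alkene geometry.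

**Further compounds**

F1 | step 5 | pent-4-en-1-ylmagnesium bromide | C=CCCC[Mg]Br
F2 | step 5 | tert-butyldimethyl{[(2R)-2-methyloct-7-en-1-yl]oxy}silane | CC(C)(C)[Si](C)(C)OC[C@H](C)CCCCC=C
F3 | step 5 | (7R)-8-bromo-7-methyloct-1-ene | BrC[C@H](C)CCCCC=C
F4 | step 5 | (6R)-7-bromo-6-methylheptanal | BrC[C@H](C)CCCCC=O
F5 | step 5 | ketene | C=C=O
F6 | step 6 | (3R,8R)-9-bromo-3-hydroxy-8-methylnonanoic acid | BrC[C@H](C)CCCC[C@@H](O)CC(=O)O
F7 | step 12 | {(2R)-6-[(2R,3R)-3-{[(tert-butyldiphenylsilyl)oxy]methyl}-4-oxooxetan-2-yl]-2-methylhexyl}zinc bromide | Br[Zn]C[C@H](C)CCCC[C@H]1OC(=O)[C@@H]1CO[Si](c2ccccc2)(c2ccccc2)C(C)(C)C
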